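Ring B is O1, C2, C3, O4. Ring A is C4a, C5 (OMe), C6, C7 (side chain), C8, C8a. Ring C is the 3,4,5-trimethoxyphenyl group on C2, and the methyl group sits on C3.
Retrosynthesis: cut the side-chain C=C at C7 (Wittig), take the C3 methyl back to an exocyclic C3=CH2, then cut O4–C3 and O1–C2 in one operation. This leaves a racemic propargylic carbonate bearing ring C (from the aryl aldehyde and an ethynyl Grignard reagent) and the catechol 5-hydroxyvanillin.
Enabling feature: O4 lies para to C7, so a formyl group at C7 makes its phenol the more acidic one. C3 carries O4 and a one-carbon branch, so it maps onto the central carbon of an allenylpalladium unit. C2 is benzylic to ring C, so it maps onto the cation-stabilised terminus of the derived π-allyl complex.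
Forward: rings A and C are bought. Ring B, the only ring made, closes in step 2, followed by alkene reduction and a two-carbon chain extension.
Stereochemistry: C2 (R) comes from the chiral diphosphine on palladium in a stereoconvergent closure. C3 (R) is relayed from C2 in a radical hydrogenation that favours the trans, diequatorial ring B. The E alkene comes from a stabilised ylide.

Key step: step 2

Assumption: BINAP is used in step 2 as the enantiomer that leads to the (2R) annulation product. Analogy does not secure the sense of induction for an aryl-bearing allyl terminus, so the first run settles the choice.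

Step 1
Reactants: 1 3,4,5-trimethoxybenzaldehyde; 2 ethynylmagnesium bromide
Product: 4 racemic methyl 1-(3,4,5-trimethoxyphenyl)prop-2-yn-1-yl carbonate, via bromomagnesium propargylic alkoxide 3 (not isolated)
Conditions: 2 (1.1 equiv), THF, 0 °C; then ClCO2Me, 0 °C to rt; aq NH4Cl work-up
Reagents that add atoms: methyl chloroformate, COC(=O)Cl
Why: Grignard 1,2-addition of the acetylide to a non-enolisable aryl aldehyde followed by in-flask O-acylation of the magnesium alkoxide with the chloroformate is routine, and the carbinol carbon may stay racemic because step 2 is stereoconvergent.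

Step 2
Reactants: 4 racemic methyl 1-(3,4,5-trimethoxyphenyl)prop-2-yn-1-yl carbonate; 5 5-hydroxyvanillin (3,4-dihydroxy-5-methoxybenzaldehyde)
Product: 6 (2R)-5-methoxy-3-methylidene-2-(3,4,5-trimethoxyphenyl)-2,3-dihydro-1,4-benzodioxine-7-carbaldehyde
Conditions: Pd2(dba)3·CHCl3 (2.5 mol %), BINAP (6 mol %, enantiomer chosen for the 2R configuration of 6), degassed THF, 0 °C to rt, no added base; filtration through neutral alumina
Reagents that add atoms: none
Why: Zerovalent palladium ionises either enantiomer of 4 in an anti SN2' sense with loss of CO2 and methoxide, the methoxide deprotonates the more acidic O4–H of 5, and this phenoxide adds to the central carbon of the cationic allenyl/propargyl palladium species (O4–C3), after which proton transfer from O1–H gives a 2-aryloxy π-allyl complex with CH2 and CH(ring C) termini. The O1 phenoxide then attacks the ring C terminus anti to the metal (O1–C2), closing ring B as a six-membered ring in an exo mode (the C2–Pd bond that breaks lies outside the new ring) and leaving C3=CH2 exocyclic. The closest known reaction type is the Pd2(dba)3/BINAP annulation of benzene-1,2-diols with racemic secondary propargylic carbonates, a Tsuji–Trost-type double C–O bond formation that gives enantioenriched 2-alkylidene-3-alkyl-1,4-benzodioxanes by closure at the substituted terminus. C2 is controlled by the chiral diphosphine, because the two diastereomeric π-allyl complexes exchange faces by π–σ–π slippage through the unsubstituted CH2 terminus faster than they cyclise, so both enantiomers of 4 should converge on (2R)-6 (dynamic kinetic asymmetric transformation). The step needs selection between two phenols and between two allyl termini: the first is secured by the formyl group at C7 para to O4, the same bias that directs mono-alkylation of such catechols to this oxygen, and the second by the larger cationic character and longer Pd–C bond at the terminus stabilised by the electron-rich ring C. Since closure at that terminus is a kinetic outcome, the run is kept at or below room temperature, is stopped once 4 is consumed and is worked up without acid or added base, so that neither re-ionisation of the allylic aryl ether nor migration of the double bond to C2=C3 can erase C2.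

Step 3
Reactants: 6 (2R)-5-methoxy-3-methylidene-2-(3,4,5-trimethoxyphenyl)-2,3-dihydro-1,4-benzodioxine-7-carbaldehyde
Product: 7 (2R,3R)-5-methoxy-3-methyl-2-(3,4,5-trimethoxyphenyl)-2,3-dihydro-1,4-benzodioxine-7-carbaldehyde (trans)
Conditions: Mn(dpm)3 (10 mol %), PhSiH3, t-BuOOH, degassed i-PrOH, rt
Reagents that add atoms: none
Why: Metal-hydride hydrogen-atom-transfer hydrogenation (Mukaiyama-type radical hydrofunctionalisation) places H• from the manganese hydride on the CH2 terminus of the electron-rich 1,1-disubstituted enol ether, and the tertiary α-oxy radical at C3, held in a half-chair with ring C pseudo-equatorial, should take the second hydrogen along the axial trajectory so that the methyl group ends equatorial and trans to ring C (3R), in contrast to surface hydrogenation, which adds opposite ring C and leads to cis; the aryl ethers are inert and the formyl group is expected to react much more slowly than the alkene.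

Step 4
Reactants: 7 (2R,3R)-5-methoxy-3-methyl-2-(3,4,5-trimethoxyphenyl)-2,3-dihydro-1,4-benzodioxine-7-carbaldehyde
Product: 8 (2E)-3-[(2R,3R)-5-methoxy-3-methyl-2-(3,4,5-trimethoxyphenyl)-2,3-dihydro-1,4-benzodioxin-7-yl]prop-2-enal
Conditions: Ph3P=CHCHO (1.2 equiv), toluene, 80 °C
Reagents that add atoms: (triphenylphosphoranylidene)acetaldehyde, O=CC=P(c1ccccc1)(c1ccccc1)c1ccccc1
Why: Wittig olefination with the formyl-stabilised ylide is E-selective on aromatic aldehydes and runs without acid or base, so the C2 and C3 centres and the aryl ethers are untouched, and the small excess of ylide limits a second homologation.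

Compound list
1 | 3,4,5-trimethoxybenzaldehyde | COc1cc(C=O)cc(OC)c1OC | starting material
2 | ethynylmagnesium bromide | C#C[Mg]Br | starting material
3 | bromomagnesium 1-(3,4,5-trimethoxyphenyl)prop-2-yn-1-olate (racemic, not isolated) | COc1cc(C(C#C)O[Mg]Br)cc(OC)c1OC | intermediate
4 | methyl 1-(3,4,5-trimethoxyphenyl)prop-2-yn-1-yl carbonate (racemic) | COc1cc(C(C#C)OC(=O)OC)cc(OC)c1OC | intermediate
5 | 5-hydroxyvanillin (3,4-dihydroxy-5-methoxybenzaldehyde) | COc1cc(C=O)cc(O)c1O | starting material
6 | (2R)-5-methoxy-3-methylidene-2-(3,4,5-trimethoxyphenyl)-2,3-dihydro-1,4-benzodioxine-7-carbaldehyde | COc1cc([C@H]2Oc3cc(C=O)cc(OC)c3OC2=C)cc(OC)c1OC | intermediate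
7 | (2R,3R)-5-methoxy-3-methyl-2-(3,4,5-trimethoxyphenyl)-2,3-dihydro-1,4-benzodioxine-7-carbaldehyde | COc1cc([C@H]2Oc3cc(C=O)cc(OC)c3O[C@@H]2C)cc(OC)c1OC | intermediate
8 | (2E)-3-[(2R,3R)-5-methoxy-3-methyl-2-(3,4,5-trimethoxyphenyl)-2,3-dihydro-1,4-benzodioxin-7-yl]prop-2-enal | COc1cc([C@H]2Oc3cc(/C=C/C=O)cc(OC)c3O[C@@H]2C)cc(OC)c1OC | target

Total step count: 4. Longest linear sequence: 4 (1 → 4 → 6 → 7 → 8).

Steps most likely to fail

Step 2. Four processes threaten this step:
- Ring closure may occur at the unsubstituted allyl terminus, which is sterically easier and brings the alkene into conjugation with ring C.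
- Palladium may re-ionise the allylic aryl ether after closure.
- The first attack may go through the O1 phenol.
- Cyclisation may outrun face exchange, which erodes the enantioselectivity.

The fallback sets out from 5 and 4 and comes back at 6. It makes the two C–O bonds one at a time and in the opposite order, so no allyl terminus has to be chosen. Selective alkylation of the more acidic O4–H of 5 (allyl bromide, NaHCO3, DMF) would give 3-hydroxy-5-methoxy-4-(prop-2-en-1-yloxy)benzaldehyde F1. Copper-catalysed enantioselective propargylic etherification of 4 with the remaining O1 phenol ((CuOTf)2·C6H6, chiral Ph-pybox, i-Pr2NEt, aprotic solvent, low temperature) proceeds through a copper allenylidene. It forms O1–C2 and would give 3-{[(1S)-1-(3,4,5-trimethoxyphenyl)prop-2-yn-1-yl]oxy}-5-methoxy-4-(prop-2-en-1-yloxy)benzaldehyde F2. The descriptor is S only because ring C outranks ethynyl, and the spatial arrangement is that of (2R)-6. Allyl removal (Pd(PPh3)4, morpholine, THF) would free O4–H in 4-hydroxy-3-methoxy-5-{[(1S)-1-(3,4,5-trimethoxyphenyl)prop-2-yn-1-yl]oxy}benzaldehyde F3. Gold-catalysed 6-exo-dig hydroalkoxylation (AuCl(PPh3)/AgOTf, CH2Cl2) then adds O4–H to the internal alkyne carbon, forms O4–C3 and gives 6.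

Step 3. Three processes threaten this step:
- Facial selectivity in the second hydrogen transfer may be poor if ring C turns pseudo-axial in the radical.
- β-Scission of the benzylic C2–O1 bond from the C3 radical would open ring B and lose C2.
- The silane may slowly reduce the formyl group.

The fallback sets out from 4 and 5 and comes back at 7. It replaces radical delivery by a stereochemical relay. Step 2 run with the other enantiomer of BINAP would give (2S)-5-methoxy-3-methylidene-2-(3,4,5-trimethoxyphenyl)-2,3-dihydro-1,4-benzodioxine-7-carbaldehyde F4. Allylic strain with the exocyclic methylene pushes ring C pseudo-axial, so surface hydrogenation (H2, 1 atm, Rh/Al2O3, EtOAc) adds to the face opposite ring C. This would give cis-(2S,3R)-5-methoxy-3-methyl-2-(3,4,5-trimethoxyphenyl)-2,3-dihydro-1,4-benzodioxine-7-carbaldehyde F5. BF3·OEt2 in CH2Cl2 then ionises the benzylic C2–O1 bond reversibly, and re-closure under thermodynamic control inverts C2 to the diequatorial trans isomer 7. The untouched C3 carries the stereochemical information through this last operation.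

Step 4. The electron-rich aldehyde may react sluggishly, and the product enal may undergo a second homologation by the same ylide. The fallback sets out from 7 and comes back at 8. It builds the chain at the ester oxidation level. Horner–Wadsworth–Emmons olefination (triethyl phosphonoacetate, NaH, THF) would give ethyl (2E)-3-[(2R,3R)-5-methoxy-3-methyl-2-(3,4,5-trimethoxyphenyl)-2,3-dihydro-1,4-benzodioxin-7-yl]prop-2-enoate F6. DIBAL-H reduction (CH2Cl2, −78 °C) would give (2E)-3-[(2R,3R)-5-methoxy-3-methyl-2-(3,4,5-trimethoxyphenyl)-2,3-dihydro-1,4-benzodioxin-7-yl]prop-2-en-1-ol F7. Allylic oxidation with MnO2 (CH2Cl2, rt) then gives 8.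

Further compounds
F1 | step 2 | 3-hydroxy-5-methoxy-4-(prop-2-en-1-yloxy)benzaldehyde | COc1cc(C=O)cc(O)c1OCC=C
F2 | step 2 | 3-{[(1S)-1-(3,4,5-trimethoxyphenyl)prop-2-yn-1-yl]oxy}-5-methoxy-4-(prop-2-en-1-yloxy)benzaldehyde | COc1cc([C@H](C#C)Oc2cc(C=O)cc(OC)c2OCC=C)cc(OC)c1OC
F3 | step 2 | 4-hydroxy-3-methoxy-5-{[(1S)-1-(3,4,5-trimethoxyphenyl)prop-2-yn-1-yl]oxy}benzaldehyde | COc1cc([C@H](C#C)Oc2cc(C=O)cc(OC)c2O)cc(OC)c1OC
F4 | step 3 | (2S)-5-methoxy-3-methylidene-2-(3,4,5-trimethoxyphenyl)-2,3-dihydro-1,4-benzodioxine-7-carbaldehyde | COc1cc([C@@H]2Oc3cc(C=O)cc(OC)c3OC2=C)cc(OC)c1OC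
F5 | step 3 | cis-(2S,3R)-5-methoxy-3-methyl-2-(3,4,5-trimethoxyphenyl)-2,3-dihydro-1,4-benzodioxine-7-carbaldehyde | COc1cc([C@@H]2Oc3cc(C=O)cc(OC)c3O[C@@H]2C)cc(OC)c1OC
F6 | step 4 | ethyl (2E)-3-[(2R,3R)-5-methoxy-3-methyl-2-(3,4,5-trimethoxyphenyl)-2,3-dihydro-1,4-benzodioxin-7-yl]prop-2-enoate | COc1cc([C@H]2Oc3cc(/C=C/C(=O)OCC)cc(OC)c3O[C@@H]2C)cc(OC)c1OC
F7 | step 4 | (2E)-3-[(2R,3R)-5-methoxy-3-methyl-2-(3,4,5-trimethoxyphenyl)-2,3-dihydro-1,4-benzodioxin-7-yl]prop-2-en-1-ol | COc1cc([C@H]2Oc3cc(/C=C/CO)cc(OC)c3O[C@@H]2C)cc(OC)c1OC
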